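**Plan**

- Retrosynthesis cuts, in this order: the 3'-O–galloyl ester; the O1–C2 bond of ring C; the C2–C1' bond to ring B (at a Weinreb amide); and the C3–C4 bond (glycolate enolate plus ring A benzylic bromide).
- Forward: C3–C4 is joined first by Evans alkylation, ring B is added as a Grignard reagent, and the ketone is reduced. Ring C, the only ring made, is closed last through O1–C2. Deallylation, galloylation and hydrogenolysis finish the route.
- Enabling feature: C2 is benzylic to ring B and para to its 4'-oxygen, so it ionises readily, and the ring A oxygen O1 is placed to capture the cation in a six-membered closure.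
- Stereochemistry: C3 (S) comes from an (R)-4-benzyloxazolidinone auxiliary in the alkylation. C2 (R) is set in the ring closure under control of C3, both carbinol epimers converging on one cation.
- Protecting groups: benzyl on O3, O5, O7 and O4'; methoxymethyl on the ring A oxygen that becomes O1; allyl on O3', the site of the gallate.

Key step: step 12

Assumption: the brominated ring B aldehyde used in step 8 is taken as purchasable (it is otherwise one O-benzylation away from 5-bromosalicylaldehyde). Catechin numbering (O1, C2, C3, C4, rings A, B, C) is used throughout.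

**Route**

Step 1
Reactants: 1 2,4,6-trihydroxybenzaldehyde
Product: 2 2,4-bis(benzyloxy)-6-hydroxybenzaldehyde
Conditions: BnBr (2.1 equiv), K2CO3 (2.2 equiv), DMF, 0 °C → rt
Reagents that add atoms: benzyl bromide, BrCc1ccccc1
Why: Williamson etherification, in which the 4-hydroxyl and one ortho hydroxyl should react while the last ortho hydroxyl, held in a hydrogen bond to the formyl oxygen, is the least nucleophilic and should stay free when only two equivalents of halide are offered.

Step 2
Reactants: 2 2,4-bis(benzyloxy)-6-hydroxybenzaldehyde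
Product: 3 2,4-bis(benzyloxy)-6-(methoxymethoxy)benzaldehyde
Conditions: NaH, DMF, 0 °C; then MOMCl, 0 °C → rt
Reagents that add atoms: chloromethyl methyl ether, COCCl
Why: O-alkylation of the sodium phenoxide (Williamson-type acetal formation), since full deprotonation breaks the hydrogen bond and lets the remaining hydroxyl take up the chloromethyl ether.

Step 3
Reactants: 3 2,4-bis(benzyloxy)-6-(methoxymethoxy)benzaldehyde
Product: 4 [2,4-bis(benzyloxy)-6-(methoxymethoxy)phenyl]methanol
Conditions: NaBH4, MeOH/THF, 0 °C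
Reagents that add atoms: none
Why: Borohydride reduction of an aryl aldehyde to the benzylic alcohol, to which the ethers and the acetal are inert.

Step 4
Reactants: 4 [2,4-bis(benzyloxy)-6-(methoxymethoxy)phenyl]methanol
Product: 5 1,5-bis(benzyloxy)-2-(bromomethyl)-3-(methoxymethoxy)benzene
Conditions: PBr3 (0.4 equiv), pyridine (cat.), Et2O, –10 °C; cold aqueous NaHCO3 wash; used at once without chromatography
Reagents that add atoms: phosphorus tribromide, BrP(Br)Br
Why: Bromination of a benzylic alcohol with PBr3, buffered by pyridine so that the methoxymethyl acetal does not meet free HBr, with the electron-rich bromide kept cold and carried on crude because it ionises easily.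

Step 5
Reactants: 6 (R)-4-benzyloxazolidin-2-one; 7 benzyloxyacetyl chloride
Product: 8 (4R)-4-benzyl-3-[(benzyloxy)acetyl]oxazolidin-2-one
Conditions: n-BuLi, THF, –78 °C; then 7, –78 → 0 °C
Reagents that add atoms: none
Why: N-acylation of the lithiated oxazolidinone with an acid chloride, the standard entry to Evans imides.

Step 6
Reactants: 8 (4R)-4-benzyl-3-[(benzyloxy)acetyl]oxazolidin-2-one; 5 1,5-bis(benzyloxy)-2-(bromomethyl)-3-(methoxymethoxy)benzene
Product: 9 (4R)-4-benzyl-3-[(2S)-2-(benzyloxy)-3-[2,4-bis(benzyloxy)-6-(methoxymethoxy)phenyl]propanoyl]oxazolidin-2-one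
Conditions: 8 (1.5 equiv), NaN(SiMe3)2, THF, –78 °C; then 5 in THF, –78 → –40 °C
Reagents that add atoms: none
Why: Evans asymmetric alkylation, in which the chelated Z sodium enolate of the glycolate imide is attacked by the reactive benzylic bromide on the face opposite the 4-benzyl group of the (R)-auxiliary, which should set the benzyloxy-bearing carbon (the future C3) as S.

Step 7
Reactants: 9 (4R)-4-benzyl-3-[(2S)-2-(benzyloxy)-3-[2,4-bis(benzyloxy)-6-(methoxymethoxy)phenyl]propanoyl]oxazolidin-2-one
Product: 10 (2S)-2-(benzyloxy)-3-[2,4-bis(benzyloxy)-6-(methoxymethoxy)phenyl]-N-methoxy-N-methylpropanamide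
Conditions: MeNH(OMe)·HCl, AlMe3, CH2Cl2, –15 → 0 °C
Reagents that add atoms: N,O-dimethylhydroxylamine hydrochloride, CNOC.Cl
Why: Weinreb amide formation by transamination of the imide with the aluminium amide, which cleaves the exocyclic acyl group without touching the α stereocentre and returns the auxiliary.

Step 8
Reactants: 11 2-(benzyloxy)-5-bromobenzaldehyde
Product: 13 2-(benzyloxy)-5-bromophenol, via aryl formate 12 (not isolated)
Conditions: mCPBA, CH2Cl2, rt; NaHCO3 wash; then K2CO3 (cat.), MeOH, rt
Reagents that add atoms: 3-chloroperoxybenzoic acid, OOC(=O)c1cccc(Cl)c1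
Why: Baeyer–Villiger oxidation of an ortho-alkoxybenzaldehyde with aryl migration gives the aryl formate, which methanol cleaves to the phenol, leaving bromine para to the benzyloxy group as ring B requires.

Step 9
Reactants: 13 2-(benzyloxy)-5-bromophenol
Product: 14 2-(allyloxy)-1-(benzyloxy)-4-bromobenzene
Conditions: allyl bromide, K2CO3, DMF, rt
Reagents that add atoms: allyl bromide, C=CCBr
Why: Williamson etherification of the phenol, giving an allyl ether that is orthogonal to the benzyl ethers and should survive Grignard formation and aqueous acid.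

Step 10
Reactants: 10 (2S)-2-(benzyloxy)-3-[2,4-bis(benzyloxy)-6-(methoxymethoxy)phenyl]-N-methoxy-N-methylpropanamide; 14 2-(allyloxy)-1-(benzyloxy)-4-bromobenzene
Product: 16 (2S)-1-[3-(allyloxy)-4-(benzyloxy)phenyl]-2-(benzyloxy)-3-[2,4-bis(benzyloxy)-6-(methoxymethoxy)phenyl]propan-1-one, via arylmagnesium bromide 15 (not isolated)
Conditions: 14, Mg turnings, I2 (cat.), THF, 40 °C; then 10, THF, 0 °C; aqueous NH4Cl
Reagents that add atoms: none
Why: Grignard addition to a Weinreb amide stops at the chelated tetrahedral adduct, so the aryl ketone is released only on quench, without over-addition or epimerisation of the α-benzyloxy centre, and the C2–C1' bond is formed.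

Step 11
Reactants: 16 (2S)-1-[3-(allyloxy)-4-(benzyloxy)phenyl]-2-(benzyloxy)-3-[2,4-bis(benzyloxy)-6-(methoxymethoxy)phenyl]propan-1-one
Product: 17 (2S)-1-[3-(allyloxy)-4-(benzyloxy)phenyl]-2-(benzyloxy)-3-[2,4-bis(benzyloxy)-6-(methoxymethoxy)phenyl]propan-1-ol (both C1 epimers)
Conditions: NaBH4, MeOH/THF, 0 °C
Reagents that add atoms: none
Why: Borohydride reduction of the aryl ketone, where the new carbinol centre may form as a mixture because both epimers give the same cation in the next step.

Step 12
Reactants: 17 (2S)-1-[3-(allyloxy)-4-(benzyloxy)phenyl]-2-(benzyloxy)-3-[2,4-bis(benzyloxy)-6-(methoxymethoxy)phenyl]propan-1-ol (both C1 epimers)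
Product: 19 (2R,3S)-2-[3-(allyloxy)-4-(benzyloxy)phenyl]-3,5,7-tris(benzyloxy)chroman, via free phenol 18 (not isolated)
Conditions: HCl (3 M aq.), MeOH/THF, 0.02 M, 45 °C
Reagents that add atoms: none
Why: Acid hydrolyses the aryl methoxymethyl acetal to the free phenol 18 and protonates the benzylic hydroxyl, and loss of water from either C1 epimer gives the same planar cation at the future C2, stabilised through ring B by the para 4'-benzyloxy oxygen (a quinone-methide-like oxocarbenium ion). The ring A oxygen O1 adds to this cation in an SN1 etherification, the closest known reaction type being the acid-mediated cyclisation of 1-aryl-3-(2-hydroxyaryl)propane-1,2-diols and their methoxymethyl ethers to 2,3-trans-flavan-3-ols. Ring C closes in the 6-exo-trig mode, the cationic carbon lying in the new ring and its π bond to ring B outside it. The new stereocentre C2 is controlled by C3: in the chair-like transition state, allylic 1,3-strain with the coplanar ring B places C3–H, not C3–OBn, beside the aryl plane, so O1 bonds on the face that leaves aryl and benzyloxy trans and both equatorial, giving 2R from 3S. The step needs diastereoselectivity at C2 and chemoselectivity for the acetal and the carbinol; the first is secured by the C3 benzyloxy group and backed by the reversibility of ionisation at the para-alkoxybenzylic ether, the second by the inertness of benzyl and allyl ethers to dilute acid. Methanol removes the methoxymethyl fragment as dimethoxymethane, and high dilution keeps ring A of a second molecule from attacking the cation.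

Step 13
Reactants: 19 (2R,3S)-2-[3-(allyloxy)-4-(benzyloxy)phenyl]-3,5,7-tris(benzyloxy)chroman
Product: 20 2-(benzyloxy)-5-[(2R,3S)-3,5,7-tris(benzyloxy)chroman-2-yl]phenol
Conditions: Pd(PPh3)4 (5 mol%), morpholine, THF, rt
Reagents that add atoms: none
Why: Tsuji–Trost-type deallylation, in which the zerovalent palladium complex ionises the aryl allyl ether to a π-allyl complex that morpholine intercepts, freeing the 3'-phenol while the benzyl ethers stay.

Step 14
Reactants: 20 2-(benzyloxy)-5-[(2R,3S)-3,5,7-tris(benzyloxy)chroman-2-yl]phenol; 21 3,4,5-tris(benzyloxy)benzoic acid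
Product: 22 2-(benzyloxy)-5-[(2R,3S)-3,5,7-tris(benzyloxy)chroman-2-yl]phenyl 3,4,5-tris(benzyloxy)benzoate
Conditions: DCC, DMAP (cat.), CH2Cl2, 0 °C → rt
Reagents that add atoms: none
Why: Steglich esterification, in which the carbodiimide-activated acid is passed through the acylpyridinium ion to the only free hydroxyl, the 3'-phenol.

Step 15
Reactants: 22 2-(benzyloxy)-5-[(2R,3S)-3,5,7-tris(benzyloxy)chroman-2-yl]phenyl 3,4,5-tris(benzyloxy)benzoate
Product: 23 2-hydroxy-5-[(2R,3S)-3,5,7-trihydroxychroman-2-yl]phenyl 3,4,5-trihydroxybenzoate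
Conditions: H2 (1 atm), Pd(OH)2 on carbon, THF/EtOAc, rt
Reagents that add atoms: none
Why: Hydrogenolysis of the seven benzyl ethers under neutral, alcohol-free conditions should leave the aryl ester and the chroman C–O bonds in place and does not touch C2 or C3.

**Compound list**

1 | 2,4,6-trihydroxybenzaldehyde | O=Cc1c(O)cc(O)cc1O | starting material
2 | 2,4-bis(benzyloxy)-6-hydroxybenzaldehyde | O=Cc1c(O)cc(OCc2ccccc2)cc1OCc1ccccc1 | intermediate
3 | 2,4-bis(benzyloxy)-6-(methoxymethoxy)benzaldehyde | O=Cc1c(OCOC)cc(OCc2ccccc2)cc1OCc1ccccc1 | intermediate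
4 | [2,4-bis(benzyloxy)-6-(methoxymethoxy)phenyl]methanol | OCc1c(OCOC)cc(OCc2ccccc2)cc1OCc1ccccc1 | intermediate
5 | 1,5-bis(benzyloxy)-2-(bromomethyl)-3-(methoxymethoxy)benzene | BrCc1c(OCOC)cc(OCc2ccccc2)cc1OCc1ccccc1 | intermediate
6 | (R)-4-benzyloxazolidin-2-one | O=C1N[C@H](Cc2ccccc2)CO1 | starting material
7 | benzyloxyacetyl chloride | O=C(Cl)COCc1ccccc1 | starting material
8 | (4R)-4-benzyl-3-[(benzyloxy)acetyl]oxazolidin-2-one | O=C(COCc1ccccc1)N1[C@H](Cc2ccccc2)COC1=O | intermediate
9 | (4R)-4-benzyl-3-[(2S)-2-(benzyloxy)-3-[2,4-bis(benzyloxy)-6-(methoxymethoxy)phenyl]propanoyl]oxazolidin-2-one | O=C([C@@H](OCc1ccccc1)Cc1c(OCOC)cc(OCc2ccccc2)cc1OCc1ccccc1)N1[C@H](Cc2ccccc2)COC1=O | intermediate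
10 | (2S)-2-(benzyloxy)-3-[2,4-bis(benzyloxy)-6-(methoxymethoxy)phenyl]-N-methoxy-N-methylpropanamide | CON(C)C(=O)[C@@H](OCc1ccccc1)Cc1c(OCOC)cc(OCc2ccccc2)cc1OCc1ccccc1 | intermediate
11 | 2-(benzyloxy)-5-bromobenzaldehyde | O=Cc1cc(Br)ccc1OCc1ccccc1 | starting material
12 | 2-(benzyloxy)-5-bromophenyl formate | O=COc1cc(Br)ccc1OCc1ccccc1 | intermediate
13 | 2-(benzyloxy)-5-bromophenol | Oc1cc(Br)ccc1OCc1ccccc1 | intermediate
14 | 2-(allyloxy)-1-(benzyloxy)-4-bromobenzene | C=CCOc1cc(Br)ccc1OCc1ccccc1 | intermediate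
15 | [3-(allyloxy)-4-(benzyloxy)phenyl]magnesium bromide | C=CCOc1cc([Mg]Br)ccc1OCc1ccccc1 | intermediate
16 | (2S)-1-[3-(allyloxy)-4-(benzyloxy)phenyl]-2-(benzyloxy)-3-[2,4-bis(benzyloxy)-6-(methoxymethoxy)phenyl]propan-1-one | O=C(c1ccc(OCc2ccccc2)c(OCC=C)c1)[C@@H](OCc1ccccc1)Cc1c(OCOC)cc(OCc2ccccc2)cc1OCc1ccccc1 | intermediate
17 | (2S)-1-[3-(allyloxy)-4-(benzyloxy)phenyl]-2-(benzyloxy)-3-[2,4-bis(benzyloxy)-6-(methoxymethoxy)phenyl]propan-1-ol, both C1 epimers | OC(c1ccc(OCc2ccccc2)c(OCC=C)c1)[C@@H](OCc1ccccc1)Cc1c(OCOC)cc(OCc2ccccc2)cc1OCc1ccccc1 | intermediate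
18 | (2S)-1-[3-(allyloxy)-4-(benzyloxy)phenyl]-2-(benzyloxy)-3-[2,4-bis(benzyloxy)-6-hydroxyphenyl]propan-1-ol, both C1 epimers | OC(c1ccc(OCc2ccccc2)c(OCC=C)c1)[C@@H](OCc1ccccc1)Cc1c(O)cc(OCc2ccccc2)cc1OCc1ccccc1 | intermediate
19 | (2R,3S)-2-[3-(allyloxy)-4-(benzyloxy)phenyl]-3,5,7-tris(benzyloxy)chroman | C=CCOc1cc([C@H]2Oc3cc(OCc4ccccc4)cc(OCc4ccccc4)c3C[C@@H]2OCc2ccccc2)ccc1OCc1ccccc1 | intermediate
20 | 2-(benzyloxy)-5-[(2R,3S)-3,5,7-tris(benzyloxy)chroman-2-yl]phenol | Oc1cc([C@H]2Oc3cc(OCc4ccccc4)cc(OCc4ccccc4)c3C[C@@H]2OCc2ccccc2)ccc1OCc1ccccc1 | intermediate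
21 | 3,4,5-tris(benzyloxy)benzoic acid | OC(=O)c1cc(OCc2ccccc2)c(OCc2ccccc2)c(OCc2ccccc2)c1 | starting material
22 | 2-(benzyloxy)-5-[(2R,3S)-3,5,7-tris(benzyloxy)chroman-2-yl]phenyl 3,4,5-tris(benzyloxy)benzoate | O=C(Oc1cc([C@H]2Oc3cc(OCc4ccccc4)cc(OCc4ccccc4)c3C[C@@H]2OCc2ccccc2)ccc1OCc1ccccc1)c1cc(OCc2ccccc2)c(OCc2ccccc2)c(OCc2ccccc2)c1 | intermediate
23 | 2-hydroxy-5-[(2R,3S)-3,5,7-trihydroxychroman-2-yl]phenyl 3,4,5-trihydroxybenzoate | O=C(Oc1cc([C@H]2Oc3cc(O)cc(O)c3C[C@@H]2O)ccc1O)c1cc(O)c(O)c(O)c1 | target

**Step count**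

Total step count: 15.
Longest linear sequence: 12 steps (steps 1–4, 6, 7 and 10–15, from 1 to 23).

**Steps most likely to fail**

Step 6. The bromide 5 carries three ring oxygens ortho and para to the bromomethyl group and may be lost by ionisation and self-alkylation before the enolate captures it. The enolate may also decompose if the temperature has to be raised. The fallback makes the C3–C4 bond by an aldol addition to the aldehyde instead of a substitution at a benzylic halide. It sets out from aldehyde 3 and acid chloride 7. The enantiomeric imide (4S)-4-benzyl-3-[(benzyloxy)acetyl]oxazolidin-2-one F1 is prepared as in step 5 from (S)-4-benzyloxazolidin-2-one. It is enolised with Bu2BOTf and Et3N in CH2Cl2 and added to 3 (Evans boron aldol). This should give the syn adduct (4S)-4-benzyl-3-[(2S,3R)-2-(benzyloxy)-3-[2,4-bis(benzyloxy)-6-(methoxymethoxy)phenyl]-3-hydroxypropanoyl]oxazolidin-2-one F2. The opposite auxiliary is needed because the boron aldol and the chelated alkylation use opposite enolate faces. The benzylic hydroxyl, flanked by the same three donor oxygens, is then removed by ionic hydrogenation (Et3SiH, CF3CO2H, CH2Cl2, –40 °C, below the temperature at which the aryl acetal is cleaved). This gives (4S)-4-benzyl-3-[(2S)-2-(benzyloxy)-3-[2,4-bis(benzyloxy)-6-(methoxymethoxy)phenyl]propanoyl]oxazolidin-2-one F3. Transamination under the conditions of step 7 brings the material back to the route at Weinreb amide 10.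

Step 12. Capture of the cation may show poor facial selectivity and leave too much of the 2,3-cis isomer. Proton loss from the cation toward C3 would also erode the C3 centre. The fallback closes ring C by a stereospecific SN2 etherification that avoids the cation. It sets out from Weinreb amide 10, where no ionisable carbinol is present yet. The acetal is cleaved first (HCl, MeOH, rt) to give (2S)-2-(benzyloxy)-3-[2,4-bis(benzyloxy)-6-hydroxyphenyl]-N-methoxy-N-methylpropanamide F4. Excess Grignard reagent 15 then gives, after a neutral quench, the hydroxy ketone (2S)-1-[3-(allyloxy)-4-(benzyloxy)phenyl]-2-(benzyloxy)-3-[2,4-bis(benzyloxy)-6-hydroxyphenyl]propan-1-one F5. Felkin–Anh reduction with KBH(s-Bu)3 in THF at –78 °C should favour the syn alcohol (1S,2S)-1-[3-(allyloxy)-4-(benzyloxy)phenyl]-2-(benzyloxy)-3-[2,4-bis(benzyloxy)-6-hydroxyphenyl]propan-1-ol F6. An intramolecular Mitsunobu etherification (PPh3, DIAD, THF, 0 °C) then joins O1 to the carbinol carbon with inversion and returns to the route at chroman 19.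

Step 15. Once the 4'-hydroxyl is free, the galloyl group may migrate from the 3'- to the 4'-oxygen or be lost by solvolysis. The benzylic O1–C2 bond may also be opened on the metal surface. The fallback removes the benzyl groups from 22 without hydrogen or metal: BCl3 with pentamethylbenzene as benzyl cation scavenger in CH2Cl2 at –78 °C, followed by a methanol quench at low temperature. These Lewis acidic conditions do not promote acyl migration in catechol monoesters and spare the aryl ester. The fallback goes from 22 directly to 23 and makes no new compound, F0.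

**Further compounds**

F1 | step 6 | (4S)-4-benzyl-3-[(benzyloxy)acetyl]oxazolidin-2-one | O=C(COCc1ccccc1)N1[C@@H](Cc2ccccc2)COC1=O
F2 | step 6 | (4S)-4-benzyl-3-[(2S,3R)-2-(benzyloxy)-3-[2,4-bis(benzyloxy)-6-(methoxymethoxy)phenyl]-3-hydroxypropanoyl]oxazolidin-2-one | O=C([C@@H](OCc1ccccc1)[C@H](O)c1c(OCOC)cc(OCc2ccccc2)cc1OCc1ccccc1)N1[C@@H](Cc2ccccc2)COC1=O
F3 | step 6 | (4S)-4-benzyl-3-[(2S)-2-(benzyloxy)-3-[2,4-bis(benzyloxy)-6-(methoxymethoxy)phenyl]propanoyl]oxazolidin-2-one | O=C([C@@H](OCc1ccccc1)Cc1c(OCOC)cc(OCc2ccccc2)cc1OCc1ccccc1)N1[C@@H](Cc2ccccc2)COC1=O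
F4 | step 12 | (2S)-2-(benzyloxy)-3-[2,4-bis(benzyloxy)-6-hydroxyphenyl]-N-methoxy-N-methylpropanamide | CON(C)C(=O)[C@@H](OCc1ccccc1)Cc1c(O)cc(OCc2ccccc2)cc1OCc1ccccc1
F5 | step 12 | (2S)-1-[3-(allyloxy)-4-(benzyloxy)phenyl]-2-(benzyloxy)-3-[2,4-bis(benzyloxy)-6-hydroxyphenyl]propan-1-one | O=C(c1ccc(OCc2ccccc2)c(OCC=C)c1)[C@@H](OCc1ccccc1)Cc1c(O)cc(OCc2ccccc2)cc1OCc1ccccc1
F6 | step 12 | (1S,2S)-1-[3-(allyloxy)-4-(benzyloxy)phenyl]-2-(benzyloxy)-3-[2,4-bis(benzyloxy)-6-hydroxyphenyl]propan-1-ol | O[C@@H](c1ccc(OCc2ccccc2)c(OCC=C)c1)[C@@H](OCc1ccccc1)Cc1c(O)cc(OCc2ccccc2)cc1OCc1ccccc1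
F0 | step 15 | none | none
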